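The step that makes L and the step that consumes it both run in proportion to [Q], so I set them against each other directly.

    J + Z → Z + E (k1 = 220 L mol⁻¹ h⁻¹)
    D + E ⇌ D.E (K2 = 470 L mol⁻¹, k2 = 3400 L mol⁻¹ h⁻¹)
    Q + D.E → D + L (k3 = 42 L mol⁻¹ h⁻¹)
    Q + L → Q.L (k4 = 0.016 L mol⁻¹ h⁻¹)

| setting | theta | epsilon | eta |
|---|---|---|---|
| J | 0.36 M | 0.36 M | 0.36 M |
| Q | 0.300 M | 0.600 M | 1.50 M |
| Z | 1.8 mM | 1.8 mM | 1.8 mM |
| D | 0.47 mM | 0.47 mM | 0.47 mM |
| time | 2.5 d | 2.5 d | 2.5 d |

* amount of L at the end, in percent of the J charged for theta, epsilon, eta, in this order
* the shape of the row from first to last (rises all the way / falls, then rises / hardly changes / falls all the way / rises, then falls)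

- "hardly changes" means that all values lie within two and a half points (for a concentration: within two and a half percent of the largest)
- run time (theta): 2.5 d

1. I first turned the constants into times. J had a lifetime of about 2.53 h under Z, against a run of 2.5 d, so I treated E as standing in the place of J from early on.

2. Free D met E at 1220 h⁻¹, while D.E met Q at 63.0 h⁻¹ even in eta, so as long as E stood in quantity I took D.E as the resting state of D, and L was made at 42 L mol⁻¹ h⁻¹ times the D charged times [Q].

3. L was lost at 0.016 L mol⁻¹ h⁻¹ times [L][Q], so [Q] cancelled from the comparison. The value 1.23 M I called the balance level, the [L] at which making and loss are equal with D held wholly as D.E; the ratio of making to loss is this level, times the share of D present as D.E, over [L]. It stood above the J charged, so I expected L to rise while D.E lasted.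

4. With D so held, I reckoned Q to decay at 0.0197 h⁻¹, so in theta the step could make 0.208 M by the end, less than the J charged. I therefore expected E to outlast the run in theta, and the balance level reduced the figure for L to 0.192 M, or 53.2% of J.

5. By the same reckoning, epsilon would clear E at about 46.4 h and eta at about 13.9 h, and I put L at 0.312 M at that moment in both. After that I let L decay against the Q left, which I held fixed, and this gave 0.296 M for epsilon and 0.135 M for eta, or 82.3% and 37.4% of J. My row therefore rose, then fell, and holding Q fixed put my eta figure on the low side.

The forecast gave 51%, 85% and 44%, rises, then falls, holding that “D stays nearly saturated as D.E”, and its eta figure stood above mine.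

The simulation gave 51.2%, 84.2% and 42.4%, rises, then falls. In theta at 2.50 d, with D.E at 98.1% of the D charged and L at 51.2% of J, the balance level gives a ratio of 6.56, and L was being made 6.57 times faster than it was used up. In eta at 1.25 d, with D.E at 0.00694% and L at 67.6%, the same ratio is 3.52 × 10⁻⁴, and L went on to 42.4% at 2.50 d.

(The constants used here come from no measurement; the run is a simulation.)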